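At 8.0 h each mole of substrate charged stands in one entry of a ledger: substrate, intermediate, target or side product. Substrate is the limiting reagent, since its charge is smaller than that of partner, so I keep the books in percent of it.

| flask | substrate | partner | remark | time |
|---|---|---|---|---|
| dusk | 1 M | 1.5 M | the very flask that is asked about, followed so far |  |
| summer | 1 M | 1 M | run made earlier |  |
| flask | 1.0 M | 1.50 M |  | 8.0 h |

| run | time / h | target / % | side product / % |
|---|---|---|---|
| dusk | 0.500 | 0.1 | 3.1 |
| dusk | 1.00 | 1.1 | 8.5 |
| dusk | 1.50 | 4.9 | 13.2 |
| dusk | 2.00 | 6.1 | 18.6 |
| dusk | 2.50 | 7.7 | 21.5 |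
| dusk | 3.00 | 9.5 | 26.7 |
| summer | 0.417 | 0 | 2.3 |
| summer | 0.667 | 0.9 | 4.3 |
| summer | 1.33 | 2.1 | 11.9 |
| summer | 2.00 | 3.9 | 17.1 |
| summer | 3.00 | 6.1 | 26.7 |
| summer | 6.00 | 11.6 | 45.6 |

(standard deviation of a reading: 0.5 percentage points)

- target present at 8.0 h, in percent of the substrate charged
- side product present at 8.0 h, in percent of the substrate charged
- intermediate present at 8.0 h, in percent of the substrate charged
- concentration of partner at 8.0 h, in M

- the numbers in the tables scatter by 0.5 percentage points (one standard deviation)

The readings fill the target and side-product entries, so I call the remainder the unfinished share. In the dusk run it falls from 90.4% at 1.00 h to 63.8% at 3.00 h. Over its first 0.500 h the dusk flask makes side product at 0.0620 h⁻¹ of the charge, slower than the 0.0910 h⁻¹ of the later mean, and target lags too. I read this as a stock that substrate fills early and both products drain, so I book the unfinished share at 8.0 h as intermediate.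

Replacing the curve by its mean gives 0.174 h⁻¹: this is the drain constant, the mean fall per hour in the logarithm of the unfinished share. From 3.00 h it leaves 26.7%. To check the mean, the summer run at [partner] = 1 M gives a slower 0.149 h⁻¹, which would leave 30.3%, an error of 3.5 percentage points. Target took 31.6% of what finished in the dusk window. My books therefore close at target 21.2%, side product 52.1% and intermediate 26.7%. Taking one partner per target, [partner] is 1.29 M.

The forecast reads target 18.5%, side product 51%, intermediate 2.5% and partner 1.29 M, with “the intermediate staying small, a few percent”.

The flask gives target 20.0%, side product 52.2%, intermediate 27.9% and partner 1.30 M, with substrate at 0%.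

    intermediate → side product (k = 0.00200 min⁻¹)
    substrate → intermediate (k = 0.0260 min⁻¹)
    substrate → side product (k = 0.00100 min⁻¹)
    partner + intermediate → target (k = 5.90 × 10⁻⁴ L mol⁻¹ min⁻¹)

At 0.429 h this flask makes intermediate 9.75 times faster than it uses it, and at 4.00 h intermediate stands at 54.2% of the substrate charged. At 8.0 h the path from intermediate to side product runs 2.6 times faster than the path from intermediate to target. From 4.00 h to 8.0 h the intermediate of this flask falls on average at 0.166 h⁻¹, against my 0.174 h⁻¹. Starting from the 27.9% of intermediate that stands at 8.0 h, the drain constant leaves 0.607% at 30 h, and the neighbour flask read at that time holds 0.754% of intermediate.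

The numbers in the tables are calculated for substances that don't exist; scatter was added.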